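**Retrosynthetic overview**

- Feature: each terminal benzene ring is hexasubstituted in the order C1 butanoyl, C2 OH, C3 CH2 bridge, C4 OH, C5 CH3, C6 OCH3. The run C3–C4–C5–C6 is a masked 1,1-dimethoxy-2-methyl-3-silyloxy diene and C1–C2 a masked alkoxy ynone, so the three ring oxygens come from three different functions and no selective O-alkylation is needed.
- Agrimol B 29 ⇐ global hydrogenolysis ⇐ pentabenzyl ether 28 ⇐ double [4+2] cycloaddition/aromatisation of bis-diene 16 with two molecules of ynone 25 (bonds C2–C3 and C1–C6 of both terminal rings).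
- 16 ⇐ bis(acylketene acetal) 15 ⇐ diacid 11 + two molecules of 1,1-dimethoxypropene 13; 11 ⇐ dialdehyde 7 ⇐ diformylation and benzylation of (S)-2-methylbutanoylphloroglucinol 4 ⇐ phloroglucinol + (S)-2-methylbutanoic acid.
- Ring order: the central ring comes from phloroglucinol and is fully substituted first; both terminal rings are created last, in one step.

Key step: step 11

Remark: the ynol ether oxygen of the dienophile is carried as a benzyl ether, because tert-alkyl ynol ethers fragment to ketenes by retro-ene loss of alkene on gentle warming; this also lets all five protecting groups fall in one neutral hydrogenolysis. The side-chain centre of the target is (S), as in (S)-2-methylbutanoic acid. Where a step builds both arms, the first molecule of the small partner stands on the Reactants line and the second on the line of reagents that add atoms.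

**Route**

Step 1
Reactants: 1 (S)-2-methylbutanoic acid; 2 phloroglucinol
Product: 4 (S)-2-methyl-1-(2,4,6-trihydroxyphenyl)butan-1-one, via (S)-2-methylbutanoyl chloride 3 (not isolated)
Conditions: (COCl)2, DMF (cat.), CH2Cl2, 0 °C → rt, concentrate; then 2, AlCl3, PhNO2/CH2Cl2, rt → 40 °C; aq. HCl work-up
Reagents that add atoms: none
Why: Base-free acid chloride formation followed by AlCl3-mediated Friedel–Crafts C-acylation should stop at the monoketone because the chelated aluminium complex of the product is deactivated; no stereocenter is formed and the (S)-centre is not enolised.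

Step 2
Reactants: 4 (S)-2-methyl-1-(2,4,6-trihydroxyphenyl)butan-1-one
Product: 6 (S)-2,4,6-trihydroxy-5-(2-methylbutanoyl)benzene-1,3-dicarbaldehyde, via bis(iminium) salt 5 (not isolated)
Conditions: POCl3, DMF, EtOAc, 0 °C → rt; then H2O, 50 °C
Reagents that add atoms: N,N-dimethylformamide CN(C)C=O; water O
Why: Vilsmeier–Haack formylation: both free ring positions are flanked by two hydroxyl groups and should remain nucleophilic enough to take up a chloroiminium ion each, the bis(iminium) salt being hydrolysed to the chelated dialdehyde.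

Step 3
Reactants: 6 (S)-2,4,6-trihydroxy-5-(2-methylbutanoyl)benzene-1,3-dicarbaldehyde
Product: 7 (S)-2,4,6-tris(benzyloxy)-5-(2-methylbutanoyl)benzene-1,3-dicarbaldehyde
Conditions: BnBr, K2CO3, DMF, 50 °C
Reagents that add atoms: benzyl bromide BrCc1ccccc1
Why: Williamson O-alkylation of the three acidic phenols; C-alkylation of the fully substituted ring would cost its aromaticity, so O-benzylation in a dipolar aprotic solvent is favoured, and carbonate is too weak to enolise the ketone.

Step 4
Reactants: 7 (S)-2,4,6-tris(benzyloxy)-5-(2-methylbutanoyl)benzene-1,3-dicarbaldehyde; 8 Meldrum's acid (2,2-dimethyl-1,3-dioxane-4,6-dione)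
Product: 11 3,3'-{2,4,6-tris(benzyloxy)-5-[(S)-2-methylbutanoyl]-1,3-phenylene}dipropanoic acid, via bis(alkylidene Meldrum's acid) 9 (not isolated), via bis(alkyl Meldrum's acid) 10 (not isolated)
Conditions: 8 (2.2 equiv), HCO2H/Et3N (5:2), rt → 95 °C
Reagents that add atoms: none
Why: Reductive Knoevenagel homologation in triethylammonium formate: condensation of each aldehyde with Meldrum's acid, hydride transfer from formate to the alkylidene Meldrum's acid and, on heating, ring opening by the water of condensation with loss of acetone and CO2 should give the 3-arylpropanoic acids in one pot, benzyl ethers and the hindered aryl ketone being inert.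

Step 5
Reactants: 12 trimethyl orthopropionate
Product: 13 1,1-dimethoxypropene
Conditions: Me3SiOTf, iPr2NEt, CH2Cl2, −20 °C → rt; distil
Reagents that add atoms: none
Why: Silyl triflate ionises the orthoester to a dialkoxycarbenium ion, which the hindered amine deprotonates (Gassman-type elimination of methanol from acetals and orthoesters) to give the ketene acetal.

Step 6
Reactants: 11 3,3'-{2,4,6-tris(benzyloxy)-5-[(S)-2-methylbutanoyl]-1,3-phenylene}dipropanoic acid; 13 1,1-dimethoxypropene
Product: 15 (S)-1-[2,4,6-tris(benzyloxy)-3,5-bis(5,5-dimethoxy-4-methyl-3-oxopent-4-enyl)phenyl]-2-methylbutan-1-one, via bis(acid chloride) 14 (not isolated)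
Conditions: (COCl)2, DMF (cat.), CH2Cl2, 0 °C → rt, concentrate; then 13 (6 equiv), Et2O, 0 °C → rt
Reagents that add atoms: 1,1-dimethoxypropene (the second molecule of 13 for the second arm) CC=C(OC)OC
Why: C-Acylation of a ketene acetal by an acid chloride (McElvain acylation): each of the two acyl chlorides is attacked by the nucleophilic carbon of one molecule of 13, so that two molecules of 13 end up in 15, and each dialkoxycarbenium intermediate loses its α-proton to a further molecule of 13, which takes up HCl as methyl propanoate and chloromethane, so no amine base that could form a ketene or enolise the aryl ketone is present.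

Step 7
Reactants: 15 (S)-1-[2,4,6-tris(benzyloxy)-3,5-bis(5,5-dimethoxy-4-methyl-3-oxopent-4-enyl)phenyl]-2-methylbutan-1-one
Product: 16 (S)-1-{2,4,6-tris(benzyloxy)-3,5-bis[(Z)-5,5-dimethoxy-4-methyl-3-(trimethylsilyloxy)penta-2,4-dienyl]phenyl}-2-methylbutan-1-one
Conditions: Me3SiOTf, Et3N, Et2O, −78 → 0 °C; used crude
Reagents that add atoms: trimethylsilyl trifluoromethanesulfonate C[Si](C)(C)OS(=O)(=O)C(F)(F)F
Why: Soft enolisation: the silyl triflate activates each acylketene acetal carbonyl and Et3N removes the only α'-protons (chain CH2) to give the thermodynamically preferred (Z)-silyl dienol ethers, while the twisted, di-ortho-substituted aryl sec-butyl ketone is too hindered to enolise at low temperature and should keep its configuration.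

Step 8
Reactants: 17 benzyl alcohol; 18 trichloroethylene
Product: 20 benzyl (E)-1,2-dichlorovinyl ether, via potassium benzyl oxide 19 (not isolated)
Conditions: KH, THF, 0 °C; then 18, 0 °C → rt
Reagents that add atoms: none
Why: Greene's synthesis of 1,2-dichlorovinyl ethers: the alkoxide converts trichloroethylene into dichloroacetylene and adds to it in anti fashion, which gives the (E)-dichlorovinyl ether.

Step 9
Reactants: 20 benzyl (E)-1,2-dichlorovinyl ether; 21 butanal
Product: 24 1-(benzyloxy)hex-1-yn-3-ol (racemic), via benzyl chloroethynyl ether 22 (not isolated), via lithium benzyloxyethynide 23 (not isolated)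
Conditions: n-BuLi (2.1 equiv), THF, −78 → −40 °C; then 21, −78 °C; H2O
Reagents that add atoms: none
Why: Elimination of HCl and chlorine–lithium exchange with two equivalents of n-BuLi give the lithium alkoxyacetylide, which adds to the aldehyde (acetylide 1,2-addition); the carbinol forms racemic, which is immaterial because its stereocenter is removed in step 10.

Step 10
Reactants: 24 1-(benzyloxy)hex-1-yn-3-ol
Product: 25 1-(benzyloxy)hex-1-yn-3-one
Conditions: MnO2, CH2Cl2, rt
Reagents that add atoms: none
Why: Activated MnO2 oxidises the propargylic alcohol to the ynone under neutral conditions, which avoids the acid-triggered Meyer–Schuster rearrangement of alkoxyethynyl carbinols.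

Step 11
Reactants: 16 (S)-1-{2,4,6-tris(benzyloxy)-3,5-bis[(Z)-5,5-dimethoxy-4-methyl-3-(trimethylsilyloxy)penta-2,4-dienyl]phenyl}-2-methylbutan-1-one; 25 1-(benzyloxy)hex-1-yn-3-one
Product: 28 agrimol B penta-O-benzyl ether (terminal C4 hydroxyls free), via bis(cyclohexadiene) cycloadduct 26 (not isolated), via bis(aryl silyl ether) 27 (not isolated)
Conditions: 25 (3 equiv), toluene (1 M), 0 → 25 °C; then PPTS (cat.), MeOH/CH2Cl2, 0 °C
Reagents that add atoms: 1-(benzyloxy)hex-1-yn-3-one (the second molecule of 25 for the second arm) CCCC(=O)C#COCc1ccccc1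
Why: Each arm of 16 takes up one molecule of 25, two in all, reacting as an electron-rich vinylketene acetal in a strongly asynchronous normal-demand Diels–Alder reaction: the CH terminus that carries the bridge CH2 (nucleophilic through both the silyloxy and the acetal donors) bonds first to the benzyloxy-bearing alkyne carbon (future C3–C2), and the developing allenolate carbon then bonds to the dimethoxy-substituted terminus (future C6–C1). The closest known reaction type is the cycloaddition of 1,1-dialkoxy-3-silyloxybuta-1,3-dienes with acetylenic ketones and esters, whose adducts aromatise by loss of alcohol to resorcinol monoethers. Each terminal ring is closed by the intermolecular [4+2] event itself (in the stepwise limit by 6-exo-trig attack of the allenolate carbon on the dialkoxycarbenium ion), after which acid-assisted 1,4-elimination of methanol from the cyclohexa-1,4-diene aromatises it and methanol removes the aryl silyl group. No lasting stereocenter is formed, since the sp3 CH created at C3 becomes an arene carbon, and the (S)-centre of the side chain is a spectator under these neutral to weakly acidic conditions. The step needs regioselectivity and two-fold conversion: the first is secured by the matched polarity of the partners (donor terminus to the carbonyl-conjugated β-carbon, acetal carbon to the acyl-bearing α-carbon), the second by the (Z)-geometry, which keeps the bulky arm outside the s-cis diene, and by an excess of ynone at high concentration. The temperature is held at or below 25 °C because benzyl ynol ethers rearrange sigmatropically on warming.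

Step 12
Reactants: 28 agrimol B penta-O-benzyl ether
Product: 29 agrimol B
Conditions: H2 (1 atm), Pd/C, EtOAc/EtOH, rt
Reagents that add atoms: none
Why: Hydrogenolysis of the five aryl benzyl ethers over Pd under neutral conditions; the chelated ortho-hydroxyaryl ketones and the diarylmethane bridges should not be reduced at one atmosphere, and the absence of acid or base avoids scrambling of the methylene bridges and epimerisation of the (S)-centre.

**Compound list**

1 | (S)-2-methylbutanoic acid | CC[C@H](C)C(=O)O | starting material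
2 | phloroglucinol | Oc1cc(O)cc(O)c1 | starting material
3 | (S)-2-methylbutanoyl chloride | CC[C@H](C)C(=O)Cl | intermediate
4 | (S)-2-methyl-1-(2,4,6-trihydroxyphenyl)butan-1-one | CC[C@H](C)C(=O)c1c(O)cc(O)cc1O | intermediate
5 | bis(iminium) salt: (S)-3,5-bis(dimethyliminiomethyl)-2,4,6-trihydroxyphenyl sec-butyl ketone dichloride | CC[C@H](C)C(=O)c1c(O)c(C=[N+](C)C)c(O)c(C=[N+](C)C)c1O.[Cl-].[Cl-] | intermediate
6 | (S)-2,4,6-trihydroxy-5-(2-methylbutanoyl)benzene-1,3-dicarbaldehyde | CC[C@H](C)C(=O)c1c(O)c(C=O)c(O)c(C=O)c1O | intermediate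
7 | (S)-2,4,6-tris(benzyloxy)-5-(2-methylbutanoyl)benzene-1,3-dicarbaldehyde | CC[C@H](C)C(=O)c1c(OCc2ccccc2)c(C=O)c(OCc2ccccc2)c(C=O)c1OCc1ccccc1 | intermediate
8 | Meldrum's acid (2,2-dimethyl-1,3-dioxane-4,6-dione) | CC1(C)OC(=O)CC(=O)O1 | starting material
9 | bis(alkylidene Meldrum's acid) of 7 | CC[C@H](C)C(=O)c1c(OCc2ccccc2)c(C=C2C(=O)OC(C)(C)OC2=O)c(OCc2ccccc2)c(C=C2C(=O)OC(C)(C)OC2=O)c1OCc1ccccc1 | intermediate
10 | bis(alkyl Meldrum's acid) | CC[C@H](C)C(=O)c1c(OCc2ccccc2)c(CC2C(=O)OC(C)(C)OC2=O)c(OCc2ccccc2)c(CC2C(=O)OC(C)(C)OC2=O)c1OCc1ccccc1 | intermediate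
11 | 3,3'-{2,4,6-tris(benzyloxy)-5-[(S)-2-methylbutanoyl]-1,3-phenylene}dipropanoic acid | CC[C@H](C)C(=O)c1c(OCc2ccccc2)c(CCC(=O)O)c(OCc2ccccc2)c(CCC(=O)O)c1OCc1ccccc1 | intermediate
12 | trimethyl orthopropionate | CCC(OC)(OC)OC | starting material
13 | 1,1-dimethoxypropene | CC=C(OC)OC | intermediate
14 | bis(acid chloride) of 11 | CC[C@H](C)C(=O)c1c(OCc2ccccc2)c(CCC(=O)Cl)c(OCc2ccccc2)c(CCC(=O)Cl)c1OCc1ccccc1 | intermediate
15 | (S)-1-[2,4,6-tris(benzyloxy)-3,5-bis(5,5-dimethoxy-4-methyl-3-oxopent-4-enyl)phenyl]-2-methylbutan-1-one | CC[C@H](C)C(=O)c1c(OCc2ccccc2)c(CCC(=O)C(C)=C(OC)OC)c(OCc2ccccc2)c(CCC(=O)C(C)=C(OC)OC)c1OCc1ccccc1 | intermediate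
16 | (S)-1-{2,4,6-tris(benzyloxy)-3,5-bis[(Z)-5,5-dimethoxy-4-methyl-3-(trimethylsilyloxy)penta-2,4-dienyl]phenyl}-2-methylbutan-1-one (bis-diene) | CC[C@H](C)C(=O)c1c(OCc2ccccc2)c(C/C=C(\O[Si](C)(C)C)C(C)=C(OC)OC)c(OCc2ccccc2)c(C/C=C(\O[Si](C)(C)C)C(C)=C(OC)OC)c1OCc1ccccc1 | intermediate
17 | benzyl alcohol | OCc1ccccc1 | starting material
18 | trichloroethylene | ClC=C(Cl)Cl | starting material
19 | potassium benzyl oxide | [K+].[O-]Cc1ccccc1 | intermediate
20 | benzyl (E)-1,2-dichlorovinyl ether | Cl/C=C(/Cl)OCc1ccccc1 | intermediate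
21 | butanal | CCCC=O | starting material
22 | benzyl chloroethynyl ether | ClC#COCc1ccccc1 | intermediate
23 | lithium benzyloxyethynide | [Li+].[C-]#COCc1ccccc1 | intermediate
24 | 1-(benzyloxy)hex-1-yn-3-ol (racemic) | CCCC(O)C#COCc1ccccc1 | intermediate
25 | 1-(benzyloxy)hex-1-yn-3-one | CCCC(=O)C#COCc1ccccc1 | intermediate
26 | bis(cyclohexadiene) cycloadduct (mixture of diastereomers at the two ring CH carbons) | CC[C@H](C)C(=O)c1c(OCc2ccccc2)c(CC2C(OCc3ccccc3)=C(C(=O)CCC)C(OC)(OC)C(C)=C2O[Si](C)(C)C)c(OCc2ccccc2)c(CC2C(OCc3ccccc3)=C(C(=O)CCC)C(OC)(OC)C(C)=C2O[Si](C)(C)C)c1OCc1ccccc1 | intermediate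
27 | bis(aryl trimethylsilyl ether) of 28 | CC[C@H](C)C(=O)c1c(OCc2ccccc2)c(Cc2c(OCc3ccccc3)c(C(=O)CCC)c(OC)c(C)c2O[Si](C)(C)C)c(OCc2ccccc2)c(Cc2c(OCc3ccccc3)c(C(=O)CCC)c(OC)c(C)c2O[Si](C)(C)C)c1OCc1ccccc1 | intermediate
28 | agrimol B penta-O-benzyl ether (central tri-O-benzyl, terminal C2 O-benzyl, terminal C4 OH free) | CC[C@H](C)C(=O)c1c(OCc2ccccc2)c(Cc2c(OCc3ccccc3)c(C(=O)CCC)c(OC)c(C)c2O)c(OCc2ccccc2)c(Cc2c(OCc3ccccc3)c(C(=O)CCC)c(OC)c(C)c2O)c1OCc1ccccc1 | intermediate
29 | agrimol B | CCCC(=O)c1c(O)c(Cc2c(O)c(Cc3c(O)c(C)c(OC)c(C(=O)CCC)c3O)c(O)c(C(=O)[C@@H](C)CC)c2O)c(O)c(C)c1OC | target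

**Step count**

Total: 12 steps. Longest linear sequence: 8 steps (steps 1, 2, 3, 4, 6, 7, 11, 12).

**Steps most likely to fail**

1. Step 11. The cycloaddition may stall. The benzyloxy donor weakens the ynone as a dienophile, and the diene terminus that must bond first carries a bulky benzylic arm. Protodesilylation or hydrolysis of the diene, or thermal rearrangement of the ynol ether, could then outrun the second ring formation and leave a one-armed product.
Fallback, setting out from 13, 25 and 4 and coming back at 29: the terminal rings are built first on an unhindered diene and the bridges are made afterwards. Acetyl chloride acylates 13 to 4,4-dimethoxy-3-methylbut-3-en-2-one F1. Me3SiOTf/Et3N converts this into 1,1-dimethoxy-2-methyl-3-(trimethylsilyloxy)buta-1,3-diene F2. Its unsubstituted terminus should add to 25 (toluene, rt; then PPTS, MeOH) to give 1-[6-(benzyloxy)-4-hydroxy-2-methoxy-3-methylphenyl]butan-1-one F3. Hydrogenolysis (H2, Pd/C) gives 1-(4,6-dihydroxy-2-methoxy-3-methylphenyl)butan-1-one F4. In parallel, 4 is aminomethylated twice with Eschenmoser's salt [Me2N=CH2]I to the bis-Mannich base (S)-1-[3,5-bis(dimethylaminomethyl)-2,4,6-trihydroxyphenyl]-2-methylbutan-1-one F5. Heating F5 with two equivalents of F4 in dioxane should expel dimethylamine; the ortho-quinone methides so formed are trapped by the only free ring carbon of F4 to give 29.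

2. Step 6. The activated acyl groups may be lost by intramolecular O-acylation of a neighbouring benzyl ether (lactonisation with expulsion of benzyl chloride). Chloride may also demethylate the dialkoxycarbenium intermediate to a β-keto ester instead of the intermediate losing a proton.
Fallback, setting out from 7 and coming back at 15: the ketone carbon is brought in as a nucleophile instead. The lithium enolate (LDA, THF, −78 °C) of 4,4-dimethoxy-3-methylbut-3-en-2-one F6 (identical with F1, from 13 and acetyl chloride) adds to both aldehydes of 7 to give the bis(β-hydroxy ketone) F7 (mixture of carbinol diastereomers). MsCl/Et3N dehydrates it to the bis[(E)-enone] F8. Conjugate reduction with Stryker's reagent [(Ph3P)CuH]6 should saturate only the disubstituted enone double bonds, the tetrasubstituted donor-substituted ketene acetal double bonds being inert, and return 15.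

3. Step 3. O-Alkylation may stay incomplete because the phenoxides, each stabilised by two ortho carbonyl groups, are poor nucleophiles, and dearomatising C-benzylation may compete.
Fallback, setting out from 4 and coming back at 11: the phenols are protected before the ring is loaded with carbonyl groups, and the arms are attached by cross-coupling. 4 is tri-O-benzylated (BnBr, K2CO3, DMF) to (S)-2-methyl-1-[2,4,6-tris(benzyloxy)phenyl]butan-1-one F9. NBS in MeCN brominates the two activated ring positions to give (S)-1-[2,4,6-tris(benzyloxy)-3,5-dibromophenyl]-2-methylbutan-1-one F10. Double Negishi coupling with (3-ethoxy-3-oxopropyl)zinc bromide (Pd(OAc)2/SPhos, THF, 50 °C) gives diethyl 3,3'-{2,4,6-tris(benzyloxy)-5-[(S)-2-methylbutanoyl]-1,3-phenylene}dipropanoate F11. Saponification (LiOH, THF/H2O, rt) returns 11.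

**Further compounds**

F1 | step 11 | 4,4-dimethoxy-3-methylbut-3-en-2-one | CC(=O)C(C)=C(OC)OC
F2 | step 11 | 1,1-dimethoxy-2-methyl-3-(trimethylsilyloxy)buta-1,3-diene | C=C(O[Si](C)(C)C)C(C)=C(OC)OC
F3 | step 11 | 1-[6-(benzyloxy)-4-hydroxy-2-methoxy-3-methylphenyl]butan-1-one | CCCC(=O)c1c(OCc2ccccc2)cc(O)c(C)c1OC
F4 | step 11 | 1-(4,6-dihydroxy-2-methoxy-3-methylphenyl)butan-1-one | CCCC(=O)c1c(O)cc(O)c(C)c1OC
F5 | step 11 | (S)-1-[3,5-bis(dimethylaminomethyl)-2,4,6-trihydroxyphenyl]-2-methylbutan-1-one | CC[C@H](C)C(=O)c1c(O)c(CN(C)C)c(O)c(CN(C)C)c1O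
F6 | step 6 | 4,4-dimethoxy-3-methylbut-3-en-2-one | CC(=O)C(C)=C(OC)OC
F7 | step 6 | bis(β-hydroxy ketone): (S)-1-[2,4,6-tris(benzyloxy)-3,5-bis(1-hydroxy-5,5-dimethoxy-4-methyl-3-oxopent-4-enyl)phenyl]-2-methylbutan-1-one | CC[C@H](C)C(=O)c1c(OCc2ccccc2)c(C(O)CC(=O)C(C)=C(OC)OC)c(OCc2ccccc2)c(C(O)CC(=O)C(C)=C(OC)OC)c1OCc1ccccc1
F8 | step 6 | bis[(E)-enone]: (S)-1-{2,4,6-tris(benzyloxy)-3,5-bis[(E)-5,5-dimethoxy-4-methyl-3-oxopenta-1,4-dienyl]phenyl}-2-methylbutan-1-one | CC[C@H](C)C(=O)c1c(OCc2ccccc2)c(/C=C/C(=O)C(C)=C(OC)OC)c(OCc2ccccc2)c(/C=C/C(=O)C(C)=C(OC)OC)c1OCc1ccccc1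
F9 | step 3 | (S)-2-methyl-1-[2,4,6-tris(benzyloxy)phenyl]butan-1-one | CC[C@H](C)C(=O)c1c(OCc2ccccc2)cc(OCc2ccccc2)cc1OCc1ccccc1
F10 | step 3 | (S)-1-[2,4,6-tris(benzyloxy)-3,5-dibromophenyl]-2-methylbutan-1-one | CC[C@H](C)C(=O)c1c(OCc2ccccc2)c(Br)c(OCc2ccccc2)c(Br)c1OCc1ccccc1
F11 | step 3 | diethyl 3,3'-{2,4,6-tris(benzyloxy)-5-[(S)-2-methylbutanoyl]-1,3-phenylene}dipropanoate | CC[C@H](C)C(=O)c1c(OCc2ccccc2)c(CCC(=O)OCC)c(OCc2ccccc2)c(CCC(=O)OCC)c1OCc1ccccc1
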